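**Assumption:** the target has no stereocentre and is achiral, so there is no enantiomer to select. Racemic intermediates are drawn without stereodescriptors.

**Retrosynthetic overview**
1. Target ⇐ its 3'-O-isopropyl ether (BCl3 de-isopropylation last) ⇐ the 4-aryl-3,4-dihydrocoumarin (DDQ dehydrogenation).
2. Dihydrocoumarin ⇐ intermolecular Michael addition of 2,3,5-trimethoxyphenol (through C-6, ortho to OH) to the arylidene Meldrum's acid of O-isopropylisovanillin. This forms the C4–C4a bond that joins the two aryl fragments.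
3. Arylidene Meldrum's acid ⇐ Knoevenagel condensation of 3-isopropoxy-4-methoxybenzaldehyde (from isovanillin) with Meldrum's acid.
4. 2,3,5-Trimethoxyphenol ⇐ 2,4,6-trimethoxybenzaldehyde by ortho-demethylation, benzylation, Baeyer–Villiger oxidation, methylation and hydrogenolysis.
5. Ring order: both benzene rings are bought. Only the pyranone ring is built (C4–C4a by the Michael step, O1–C2 by lactonisation in the same flask) and it is aromatised afterwards.

**Route**

Step 1
Reactants: 1 2,4,6-trimethoxybenzaldehyde
Product: 2 2-hydroxy-4,6-dimethoxybenzaldehyde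
Conditions: BCl3 (1.2 equiv, 1 M in CH2Cl2), CH2Cl2, −78 °C → rt; H2O work-up
Reagents that add atoms: none
Why: Chelation-controlled Lewis-acid ether cleavage; BCl3 bound to the aldehyde oxygen cleaves only one of the two equivalent ortho methyl ethers, and the resulting boron chelate blocks a second cleavage.

Step 2
Reactants: 2 2-hydroxy-4,6-dimethoxybenzaldehyde
Product: 3 2-(benzyloxy)-4,6-dimethoxybenzaldehyde
Conditions: BnBr, K2CO3, DMF, 60 °C
Reagents that add atoms: benzyl bromide, BrCc1ccccc1
Why: Williamson ether synthesis on the phenoxide; the benzyl group marks this oxygen as the future lactone oxygen.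

Step 3
Reactants: 3 2-(benzyloxy)-4,6-dimethoxybenzaldehyde
Product: 5 2-(benzyloxy)-4,6-dimethoxyphenol, via aryl formate 4 (not isolated)
Conditions: mCPBA, CH2Cl2, 0 °C → rt; aq. NaHCO3 wash; then K2CO3 (cat.), MeOH, rt, N2
Reagents that add atoms: mCPBA, O=C(OO)c1cccc(Cl)c1
Why: Baeyer–Villiger (Dakin-type) oxidation; the very electron-rich aryl group migrates in preference to hydrogen to give the aryl formate, which base-catalysed methanolysis converts to the phenol.

Step 4
Reactants: 5 2-(benzyloxy)-4,6-dimethoxyphenol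
Product: 6 1-(benzyloxy)-2,3,5-trimethoxybenzene
Conditions: MeI, K2CO3, acetone, reflux, N2
Reagents that add atoms: iodomethane, CI
Why: Williamson O-methylation of the phenoxide; this fixes the 2,3,5-trimethoxy pattern with no regiochemical ambiguity.

Step 5
Reactants: 6 1-(benzyloxy)-2,3,5-trimethoxybenzene
Product: 7 2,3,5-trimethoxyphenol
Conditions: H2 (1 atm), 10% Pd/C, EtOAc–MeOH, rt
Reagents that add atoms: none
Why: Catalytic hydrogenolysis of the benzyl aryl ether; methyl ethers are inert and nothing else is reducible.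

Step 6
Reactants: 8 isovanillin (3-hydroxy-4-methoxybenzaldehyde)
Product: 9 3-isopropoxy-4-methoxybenzaldehyde
Conditions: 2-bromopropane, K2CO3, DMF, 70 °C
Reagents that add atoms: 2-bromopropane, CC(C)Br
Why: Williamson ether synthesis; the isopropyl ether survives base, DDQ and hot pyridine, and can later be cleaved in the presence of methyl ethers.

Step 7
Reactants: 9 3-isopropoxy-4-methoxybenzaldehyde; 10 Meldrum's acid (2,2-dimethyl-1,3-dioxane-4,6-dione)
Product: 11 5-(3-isopropoxy-4-methoxybenzylidene)-2,2-dimethyl-1,3-dioxane-4,6-dione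
Conditions: pyrrolidinium acetate (10 mol %), toluene, rt → 50 °C
Reagents that add atoms: none
Why: Knoevenagel condensation of the very acidic Meldrum's acid with an aryl aldehyde under iminium catalysis; the symmetric acceptor has no E/Z issue.

Step 8
Reactants: 7 2,3,5-trimethoxyphenol; 11 5-(3-isopropoxy-4-methoxybenzylidene)-2,2-dimethyl-1,3-dioxane-4,6-dione
Product: 14 4-(3-isopropoxy-4-methoxyphenyl)-5,7,8-trimethoxychroman-2-one (racemic), via Michael adduct 12 (not isolated), via acid lactone 13 (not isolated)
Conditions: pyridine, 100 °C, N2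
Reagents that add atoms: none
Why: Intermolecular Michael addition of the electron-rich phenol through C-6 to the doubly activated alkylidene; only the ortho adduct is trapped, by lactonisation (loss of acetone) and decarboxylation, while para- or O-adducts revert by retro-Michael, and C-4 forms as a racemate that step 9 erases.

Step 9
Reactants: 14 4-(3-isopropoxy-4-methoxyphenyl)-5,7,8-trimethoxychroman-2-one
Product: 15 4-(3-isopropoxy-4-methoxyphenyl)-5,7,8-trimethoxy-2H-chromen-2-one
Conditions: DDQ (1.5 equiv), 1,4-dioxane, reflux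
Reagents that add atoms: none
Why: DDQ dehydrogenation; hydride abstraction from the doubly benzylic C-4–H followed by loss of H-3 gives the conjugated coumarin and removes the only stereocentre.

Step 10
Reactants: 15 4-(3-isopropoxy-4-methoxyphenyl)-5,7,8-trimethoxy-2H-chromen-2-one
Product: 16 3'-hydroxy-5,7,8,4'-tetramethoxy-4-phenylcoumarin
Conditions: BCl3 (3 equiv, 1 M in CH2Cl2), CH2Cl2, −78 → 0 °C; H2O quench
Reagents that add atoms: none
Why: Selective Lewis-acid dealkylation; the secondary isopropyl aryl ether is cleaved far faster than methyl ethers at low temperature, and no methoxy group sits ortho to a carbonyl for chelation-assisted demethylation.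

**Compound list**
1 | 2,4,6-trimethoxybenzaldehyde | COc1cc(OC)c(C=O)c(OC)c1 | starting material
2 | 2-hydroxy-4,6-dimethoxybenzaldehyde | COc1cc(O)c(C=O)c(OC)c1 | intermediate
3 | 2-(benzyloxy)-4,6-dimethoxybenzaldehyde | COc1cc(OCc2ccccc2)c(C=O)c(OC)c1 | intermediate
4 | 2-(benzyloxy)-4,6-dimethoxyphenyl formate (not isolated) | COc1cc(OCc2ccccc2)c(OC=O)c(OC)c1 | intermediate
5 | 2-(benzyloxy)-4,6-dimethoxyphenol | COc1cc(OCc2ccccc2)c(O)c(OC)c1 | intermediate
6 | 1-(benzyloxy)-2,3,5-trimethoxybenzene | COc1cc(OCc2ccccc2)c(OC)c(OC)c1 | intermediate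
7 | 2,3,5-trimethoxyphenol | COc1cc(O)c(OC)c(OC)c1 | intermediate
8 | isovanillin (3-hydroxy-4-methoxybenzaldehyde) | COc1ccc(C=O)cc1O | starting material
9 | 3-isopropoxy-4-methoxybenzaldehyde | COc1ccc(C=O)cc1OC(C)C | intermediate
10 | Meldrum's acid (2,2-dimethyl-1,3-dioxane-4,6-dione) | CC1(C)OC(=O)CC(=O)O1 | starting material
11 | 5-(3-isopropoxy-4-methoxybenzylidene)-2,2-dimethyl-1,3-dioxane-4,6-dione | COc1ccc(C=C2C(=O)OC(C)(C)OC2=O)cc1OC(C)C | intermediate
12 | 5-[(2-hydroxy-3,4,6-trimethoxyphenyl)(3-isopropoxy-4-methoxyphenyl)methyl]-2,2-dimethyl-1,3-dioxane-4,6-dione (racemic; not isolated) | COc1ccc(C(C2C(=O)OC(C)(C)OC2=O)c2c(O)c(OC)c(OC)cc2OC)cc1OC(C)C | intermediate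
13 | 4-(3-isopropoxy-4-methoxyphenyl)-5,7,8-trimethoxy-2-oxochromane-3-carboxylic acid (racemic diastereomer mixture; not isolated) | COc1ccc(C2C(C(=O)O)C(=O)Oc3c(OC)c(OC)cc(OC)c32)cc1OC(C)C | intermediate
14 | 4-(3-isopropoxy-4-methoxyphenyl)-5,7,8-trimethoxychroman-2-one (racemic) | COc1ccc(C2CC(=O)Oc3c(OC)c(OC)cc(OC)c32)cc1OC(C)C | intermediate
15 | 4-(3-isopropoxy-4-methoxyphenyl)-5,7,8-trimethoxy-2H-chromen-2-one | COc1ccc(-c2cc(=O)oc3c(OC)c(OC)cc(OC)c23)cc1OC(C)C | intermediate
16 | 3'-hydroxy-5,7,8,4'-tetramethoxy-4-phenylcoumarin (achiral) | COc1ccc(-c2cc(=O)oc3c(OC)c(OC)cc(OC)c23)cc1O | target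

**Summary**
Total step count: 10.
Longest linear sequence: 8 steps (steps 1–5, then 8, 9, 10); steps 6–7 form the second branch.

**Steps most likely to fail, with fallbacks**

Step 8 (Michael addition and lactonisation). The risks are low conversion with the electron-rich, less electrophilic arylidene, and competing para- or O-alkylation of the phenol. The fallback builds the coumarin by a Pechmann condensation instead. It sets out from aldehyde 9: aldol addition of lithio ethyl acetate (LDA, EtOAc, THF, −78 °C) gives ethyl 3-hydroxy-3-(3-isopropoxy-4-methoxyphenyl)propanoate F1. Oxidation of this benzylic alcohol (Dess–Martin periodinane, CH2Cl2, rt) gives ethyl 3-(3-isopropoxy-4-methoxyphenyl)-3-oxopropanoate F2. Pechmann condensation of F2 with phenol 7 in TFA (rt → 50 °C) then gives the coumarin directly. The fallback comes back to the route at 15, so 14 and step 9 are skipped.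

Step 9 (DDQ dehydrogenation). The risks are incomplete reaction or over-oxidation of the electron-rich rings. The fallback uses enolate chemistry instead of hydride abstraction. It sets out from 14: LiHMDS with in-situ TMSCl (THF, −78 °C) gives the silyl ketene acetal {[4-(3-isopropoxy-4-methoxyphenyl)-5,7,8-trimethoxy-4H-chromen-2-yl]oxy}trimethylsilane F3. Saegusa–Ito oxidation of F3 (Pd(OAc)2, MeCN, rt) installs the C3=C4 double bond. The fallback comes back to the route at 15.

Step 3 (Baeyer–Villiger oxidation). The risk is that the peracid over-oxidises the trioxygenated ring to quinones. The fallback sets out from salicylaldehyde 2: a classical Dakin oxidation (H2O2, aq. NaOH, 0 °C → rt, N2) gives 3,5-dimethoxybenzene-1,2-diol F4. Monobenzylation of F4 (BnBr 1.0 equiv, K2CO3 1.0 equiv, DMF, rt, N2) should occur at the less hindered, more acidic 1-OH, which is meta to both methoxy groups; any regioisomer is removed by chromatography. The fallback comes back to the route at 5, so step 2 is also replaced.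

**Further compounds**
F1 | step 8 | ethyl 3-hydroxy-3-(3-isopropoxy-4-methoxyphenyl)propanoate (racemic) | CCOC(=O)CC(O)c1ccc(OC)c(OC(C)C)c1
F2 | step 8 | ethyl 3-(3-isopropoxy-4-methoxyphenyl)-3-oxopropanoate | CCOC(=O)CC(=O)c1ccc(OC)c(OC(C)C)c1
F3 | step 9 | {[4-(3-isopropoxy-4-methoxyphenyl)-5,7,8-trimethoxy-4H-chromen-2-yl]oxy}trimethylsilane (racemic) | COc1ccc(C2C=C(O[Si](C)(C)C)Oc3c(OC)c(OC)cc(OC)c32)cc1OC(C)C
F4 | step 3 | 3,5-dimethoxybenzene-1,2-diol | COc1cc(O)c(O)c(OC)c1
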